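The data come from a simulation from invented constants, noise included.

**1.28** is the number to carry: D, the dose cost, is the moles of target lost at 5.0 min per mole of capture agent charged, as read between the east and north flasks.

common to all: starting material 0.050 M; free catalyst 3.1 mM
- east: capture agent 0.11 mM; run made earlier
- west: capture agent 0.53 mM; run made earlier
- north: capture agent 1.9 mM; run made earlier
- violet: capture agent 0.120 mM; time 5.0 min
- green: capture agent 0.250 mM; time 5.0 min
- grey: capture agent 0.500 mM; time 5.0 min
- blue: capture agent 1.00 mM; time 5.0 min
- ochre: capture agent 2.00 mM; time 5.0 min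

| run | time / min | target / % | starting material / % |
|---|---|---|---|
| east | 0.417 | 1.5 | 93.3 |
| east | 0.833 | 5.2 | 90.9 |
| east | 1.33 | 8.8 | 87.8 |
| east | 2.50 | 15.5 | 80.9 |
| east | 5.00 | 25.6 | 70.6 |
| west | 0.417 | 2.2 | 93.0 |
| west | 1.33 | 8.5 | 87.6 |
| west | 2.50 | 14.8 | 81.2 |
| west | 4.00 | 20.6 | 74.2 |
| west | 5.00 | 24.2 | 70.8 |
| north | 0.417 | 2.2 | 93.5 |
| north | 1.33 | 7.8 | 87.9 |
| north | 2.50 | 14.3 | 82.6 |
| north | 4.00 | 18.9 | 77.1 |
| north | 5.00 | 21.0 | 74.2 |

(each reading ± 0.3 percentage points)

- what was read earlier has a scatter of 0.3 percentage points, one standard deviation
- "hardly changes" means that all values lie within two and a half points (for a concentration: within two and a half percent of the largest)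

- amount of target at the end, in percent of the starting material charged for violet, green, grey, blue, ochre, in this order
- how that number moves from the first to the last of them (rises all the way / falls, then rises / falls all the way / hardly changes / rises, then falls)

The east flask, with 0.11 mM of capture agent, reached 25.6% of target, and the north flask, with 1.9 mM, reached 21.0%. The west flask lies between them at 24.2%. Taken in two steps, D reads 1.67 from east to west and 1.17 from west to north. But the first step rests on a difference of 1.4 percentage points against a scatter of 0.3 points per reading, so D is frozen at its full-span value.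

Target at the end is then reckoned as the east reading minus D times the extra capture agent, divided by the starting material charged, 0.050 M. This own reckoning gives 25.6% for violet, 23.3% for blue and 20.7% for ochre. A straight line has no turning point, so this reckoned row falls all the way.

The forecast gave 25.5%, 25.2%, 24.5%, 23.2% and 20.7%, falls all the way, “with no sign of a maximum”, which lies 0.100 points below the own reckoning at violet.

The flasks give 25.2%, 24.8%, 24.1%, 22.8% and 20.5%: the row falls all the way.

    starting material + free catalyst → catalyst intermediate A (k = 2.00 M⁻¹ s⁻¹)
    catalyst intermediate A ⇌ catalyst intermediate B (K = 0.520, k = 0.120 s⁻¹)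
    catalyst intermediate B → free catalyst + target (k = 0.120 s⁻¹)
    free catalyst → spent catalyst (k = 0.00900 s⁻¹)
    catalyst intermediate A + capture agent → trapped intermediate (k = 2.20 M⁻¹ s⁻¹)
    target + free catalyst ⇌ isomer of the product + free catalyst, rate k6*[free catalyst]*[target] forward; the back reaction follows from the equilibrium constant (K = 6.90, k = 1.30 M⁻¹ s⁻¹)

Between violet and ochre, the new row reads D as 1.25. The ochre flask holds 29.1% of the catalyst charged as trapped intermediate at the end, against 2.05% in violet, while its spent catalyst stands at 42.4%. Carried from violet's 25.2% to the blue flask, the frozen D gives 22.9%, and the blue flask stands at 22.8%.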